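**Strategy.** In the 11-membered ring the ketone carbon (C7), its sp2 α-carbon (C8) and the CH2OH group on C8 form the array O–CH2–C8–C7(=O). Read backwards this is a 1,3 O→C acyl shift. The O–CH2 unit is therefore first placed inside the ring, between C7 and C8, as a 13-membered macrolactone of a (Z)-2-iodoallyl alcohol, closed by simple lactonisation. Iodine–lithium exchange lets the C8 carbanion attack the lactone carbonyl. Collapse of the oxetane alkoxide pushes O and CH2 out of the ring and delivers at once the 11-membered carbocycle, its ketone, the ring-cis enone bond and the free CH2OH. A hydroxyl-directed epoxidation then finishes the target.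

Key step: step 18

Numbering used below:
- C11 is the quaternary ring carbon.
- C1=C2 is the disubstituted ring alkene.
- C3 is the CH–O(senecioyl) carbon.
- C4 (bearing CH3) and C5 are the oxirane carbons.
- C6 is the CHOH carbon and C7 the C=O carbon.
- C8=C9 is the enone bond, and C12 is the CH2OH carbon on C8.
- C10 is the ring CH2.

Target configuration: 3R,4S,5S,6S,11S; 1Z, 8Z.

Assumption: the Zn–ProPhenol alkynylation (step 11) is taken to follow its usual model, in which the (R,R)-ligand gives the (S)-carbinol when alkynyl outranks the aldehyde residue. The antipodal ligand is equally available.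

Step 1
Reactants: 1 geraniol
Product: 2 (2R,3R)-2,3-epoxygeraniol
Conditions: Ti(OiPr)4 (cat.), D-(−)-diethyl tartrate (cat.), t-BuOOH, 4 Å MS, CH2Cl2, −20 °C
Reagents that add atoms: tert-butyl hydroperoxide CC(C)(C)OO
Why: Sharpless asymmetric epoxidation oxidises only the allylic alkene, and D-(−)-tartrate delivers oxygen to the face that gives the (2R,3R)-oxirane, while the remote trisubstituted alkene is untouched.

Step 2
Reactants: 2 (2R,3R)-2,3-epoxygeraniol
Product: 3 (2S,3R)-3,7-dimethyl-3-[(trimethylsilyl)ethynyl]oct-6-ene-1,2-diol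
Conditions: Me3SiC≡CH, n-BuLi, then Et2AlCl, toluene, 0 °C; then 2, 0 °C to rt; Rochelle salt work-up
Reagents that add atoms: diethyl[(trimethylsilyl)ethynyl]aluminium CC[Al](CC)C#C[Si](C)(C)C
Why: In this alkynylalane opening of a 2,3-epoxy alcohol the aluminium alkoxide activates the oxirane and the alkynyl group attacks the tertiary carbon, which best carries positive charge, with SN2 inversion, so the oxirane configuration sets the quaternary centre (later C11).

Step 3
Reactants: 3 (2S,3R)-3,7-dimethyl-3-[(trimethylsilyl)ethynyl]oct-6-ene-1,2-diol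
Product: 4 (2R)-2,6-dimethyl-2-[(trimethylsilyl)ethynyl]hept-5-enal
Conditions: NaIO4, THF–H2O, 0 °C to rt
Reagents that add atoms: none
Why: Periodate glycol cleavage removes the CH2OH carbon and leaves a non-enolisable α-quaternary aldehyde, so the new centre cannot epimerise.

Step 4
Reactants: 4 (2R)-2,6-dimethyl-2-[(trimethylsilyl)ethynyl]hept-5-enal
Product: 6 (3S)-3,7-dimethyl-3-[(trimethylsilyl)ethynyl]oct-6-enal, via enol ether 5 (not isolated)
Conditions: MeOCH2PPh3Cl, KHMDS, THF, 0 °C; then 2 M HCl, THF, rt
Reagents that add atoms: (methoxymethyl)triphenylphosphonium chloride COC[P+](c1ccccc1)(c1ccccc1)c1ccccc1.[Cl-]; water O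
Why: Wittig methoxymethylenation followed by acid hydrolysis of the crude enol ether is the standard one-carbon aldehyde homologation and places C9 next to the C10 methylene.

Step 5
Reactants: 6 (3S)-3,7-dimethyl-3-[(trimethylsilyl)ethynyl]oct-6-enal
Product: 7 ethyl (2Z,5S)-2-iodo-5,9-dimethyl-5-[(trimethylsilyl)ethynyl]deca-2,8-dienoate
Conditions: Ph3P=CHCO2Et, NIS, CH2Cl2, −20 °C; then 6, rt
Reagents that add atoms: ethyl (triphenylphosphoranylidene)acetate CCOC(=O)C=P(c1ccccc1)(c1ccccc1)c1ccccc1; N-iodosuccinimide O=C1CCC(=O)N1I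
Why: This is a Wittig olefination with the α-iodo ylide made in situ, and as with other stabilised ylides the alkyl chain ends trans to the ester and therefore cis to iodine, which is the (Z)-2-iodoenoate that later fixes the enone geometry.

Step 6
Reactants: 7 ethyl (2Z,5S)-2-iodo-5,9-dimethyl-5-[(trimethylsilyl)ethynyl]deca-2,8-dienoate
Product: 8 (2Z,5S)-2-iodo-5,9-dimethyl-5-[(trimethylsilyl)ethynyl]deca-2,8-dien-1-ol
Conditions: DIBAL-H (2.2 equiv), CH2Cl2, −78 °C
Reagents that add atoms: none
Why: DIBAL-H reduces the enoate 1,2 to the allylic alcohol without touching the vinyl iodide, the silylalkyne or the alkene geometry.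

Step 7
Reactants: 8 (2Z,5S)-2-iodo-5,9-dimethyl-5-[(trimethylsilyl)ethynyl]deca-2,8-dien-1-ol
Product: 9 tert-butyldimethylsilyl ether of 8
Conditions: TBSCl, imidazole, CH2Cl2, rt
Reagents that add atoms: tert-butyldimethylsilyl chloride CC(C)(C)[Si](C)(C)Cl
Why: Standard silylation masks the primary allylic hydroxyl (C12–OH) until the lactonisation.

Step 8
Reactants: 9 tert-butyldimethylsilyl ether of 8
Product: 10 tert-butyl{[(2Z,5S)-5-ethynyl-2-iodo-5,9-dimethyldeca-2,8-dien-1-yl]oxy}dimethylsilane
Conditions: K2CO3 (cat.), MeOH, rt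
Reagents that add atoms: none
Why: Base-catalysed methanolysis cleaves only the C(sp)–Si bond, and the TBS ether and the vinyl iodide are stable to it.

Step 9
Reactants: 11 (2S)-but-3-ene-1,2-diol
Product: 12 (2S)-1,2-bis(triethylsilyloxy)but-3-ene
Conditions: TESCl (2.3 equiv), imidazole, CH2Cl2, 0 °C
Reagents that add atoms: triethylsilyl chloride CC[Si](CC)(CC)Cl
Why: Double silylation of the chiral-pool diol carries the C6 stereocentre into the route unchanged.

Step 10
Reactants: 12 (2S)-1,2-bis(triethylsilyloxy)but-3-ene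
Product: 13 (2E,4S)-2-methyl-4,5-bis(triethylsilyloxy)pent-2-enal
Conditions: methacrolein (excess), Hoveyda–Grubbs II catalyst (cat.), CH2Cl2, 40 °C
Reagents that add atoms: methacrolein CC(=C)C=O
Why: Olefin cross-metathesis of a terminal alkene with methacrolein gives the E-trisubstituted enal under thermodynamic control and leaves the allylic stereocentre untouched.

Step 11
Reactants: 10 tert-butyl{[(2Z,5S)-5-ethynyl-2-iodo-5,9-dimethyldeca-2,8-dien-1-yl]oxy}dimethylsilane; 13 (2E,4S)-2-methyl-4,5-bis(triethylsilyloxy)pent-2-enal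
Product: 14 propargylic alcohol (C2–C3 bond made; 3S by CIP at this stage, 6S, 11S; 4E, 8Z)
Conditions: (R,R)-ProPhenol (cat.), Ph3P=O (cat.), Me2Zn, toluene, 0–4 °C
Reagents that add atoms: none
Why: In this Zn–ProPhenol-catalysed asymmetric alkynylation of an enal the dinuclear zinc–ligand pocket selects the aldehyde face and sets C3, and the descriptor changes to R once the alkyne is reduced.

Step 12
Reactants: 14 propargylic alcohol
Product: 15 (1Z)-bis-allylic alcohol (3R,6S,11S)
Conditions: H2 (1 atm), Lindlar catalyst, quinoline, EtOAc, rt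
Reagents that add atoms: none
Why: Lindlar semi-hydrogenation adds H2 syn to the only alkyne and gives the Z C1=C2 bond, and the poisoned catalyst should leave the tri-substituted alkenes alone.

Step 13
Reactants: 15 (1Z)-bis-allylic alcohol; 16 senecioic acid (3-methylbut-2-enoic acid)
Product: 17 C3 senecioate
Conditions: EDC·HCl, DMAP, CH2Cl2, rt
Reagents that add atoms: none
Why: Steglich-type esterification acylates the only free hydroxyl with retention at C3 and avoids the ketene pathway that deconjugates senecioyl chloride.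

Step 14
Reactants: 17 C3 senecioate
Product: 18 C7 primary alcohol (C6–OTES and C12–OTBS kept)
Conditions: PPTS (cat.), MeOH–CH2Cl2, −10 °C
Reagents that add atoms: none
Why: In acid-catalysed methanolysis a primary triethylsilyl ether reacts much faster than a secondary one or a TBS ether, so only C7–OH is freed.

Step 15
Reactants: 18 C7 primary alcohol
Product: 19 C7 carboxylic acid
Conditions: TEMPO (cat.), PhI(OAc)2, MeCN–pH 7 buffer, rt
Reagents that add atoms: water O
Why: TEMPO/PhI(OAc)2 oxidation takes the primary alcohol through the aldehyde hydrate to the acid under base-free conditions, which protects the C6 centre next to the β,γ-alkene from epimerisation.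

Step 16
Reactants: 19 C7 carboxylic acid
Product: 20 seco acid (C6–OH and C12–OH free)
Conditions: TBAF, AcOH (1:1), THF, 0 °C to rt
Reagents that add atoms: none
Why: Buffered fluoride removes both silyl ethers while the senecioate, the vinyl iodide and the alkenes are inert.

Step 17
Reactants: 20 seco acid
Product: 21 13-membered macrolactone (ring C11-C1-C2-C3-C4-C5-C6-C7-O-C12-C8-C9-C10)
Conditions: PPh3, DIAD, toluene, high dilution (slow addition), 0 °C to rt
Reagents that add atoms: none
Why: In this Mitsunobu macrolactonisation the phosphonium activates the unhindered primary allylic hydroxyl rather than the flanked secondary C6–OH, and the carboxylate closes the ring by SN2 at C12, so the acid is never activated and C6 cannot epimerise.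

Step 18
Reactants: 21 13-membered macrolactone
Product: 24 4,5-deoxy precursor of the target (11-membered trienone diol), via dilithio species 22 (not isolated), via oxetane alkoxide 23 (not isolated)
Conditions: t-BuLi (3.1 equiv), Et2O–pentane, −100 °C; then AcOH, −100 °C to rt
Reagents that add atoms: none
Why: Proposed new method: the first equivalent of t-BuLi lithiates the C6 hydroxyl, and iodine–lithium exchange, which at −100 °C outruns addition to esters and keeps the alkene geometry, then places an sp2 carbanion on C8, 1,4 to the lactone carbonyl C7 (22). A 4-exo-trig addition gives the 2-oxido-oxetane 23, and strain-driven cleavage of its ring C–O bond expels the C12H2–O− arm, so that O and C12 leave the 13-membered ring and the 11-membered carbocycle with its ketone, its enone bond (C7 cis to C10) and its CH2OH results, driven by the change from a vinyl anion to an alkoxide. The closest known reaction types are the halogen–metal-exchange-triggered anionic ortho-Fries rearrangement of o-haloaryl esters (the same four-centre 1,3 O→C acyl shift), the Parham cyclisation of halo esters and the retro-Brook shift of 2-lithioallyl silyl ethers, but none has been shown on a 2-lithioallyl ester or used to contract a macrolactone. The only ring closed is the transient oxetane (4-exo-trig), no lasting stereocentre is formed, and C3, C6 and C11 are spectators. The step needs acyl transfer to win over β-elimination of carboxylate (allene formation with ring opening), over transfer of the C6 proton and over attack on the senecioate. The α-lithium alkoxide should secure this, because it would make the leaving carboxylate a dianion, removes the acidity of C6–H and ties lithium to the lactone carbonyl next to C8, while the senecioate can be reached only through a nine-membered transition state.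

Step 19
Reactants: 24 4,5-deoxy precursor of the target
Product: 25 CNP0163063.1 (target)
Conditions: VO(acac)2 (cat.), t-BuOOH, CH2Cl2, 0 °C
Reagents that add atoms: tert-butyl hydroperoxide CC(C)(C)OO
Why: In this vanadium-catalysed hydroxyl-directed epoxidation the C6 alkoxide delivers oxygen to the electron-rich C4=C5 bond on the face syn to C6–O in the conformer where C6–H eclipses the alkene (A1,3 strain with the C4 methyl), which is also the peripheral face of the E-alkene in the 11-membered ring, so C4 and C5 are set S,S, while the enone bond is too electron-poor and the other alkenes lack a directing hydroxyl.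

Compound list
1 | geraniol, (2E)-3,7-dimethylocta-2,6-dien-1-ol | CC(C)=CCC/C(C)=C/CO | starting material
2 | (2R,3R)-2,3-epoxygeraniol | OC[C@H]1O[C@]1(C)CCC=C(C)C | intermediate
3 | (2S,3R)-3,7-dimethyl-3-[(trimethylsilyl)ethynyl]oct-6-ene-1,2-diol | OC[C@@H](O)[C@@](C)(C#C[Si](C)(C)C)CCC=C(C)C | intermediate
4 | (2R)-2,6-dimethyl-2-[(trimethylsilyl)ethynyl]hept-5-enal | O=C[C@@](C)(C#C[Si](C)(C)C)CCC=C(C)C | intermediate
5 | (3S)-1-methoxy-3,7-dimethyl-3-[(trimethylsilyl)ethynyl]octa-1,6-diene (E/Z enol ether, not isolated) | COC=C[C@@](C)(C#C[Si](C)(C)C)CCC=C(C)C | intermediate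
6 | (3S)-3,7-dimethyl-3-[(trimethylsilyl)ethynyl]oct-6-enal | O=CC[C@@](C)(C#C[Si](C)(C)C)CCC=C(C)C | intermediate
7 | ethyl (2Z,5S)-2-iodo-5,9-dimethyl-5-[(trimethylsilyl)ethynyl]deca-2,8-dienoate | CCOC(=O)/C(I)=C/C[C@@](C)(C#C[Si](C)(C)C)CCC=C(C)C | intermediate
8 | (2Z,5S)-2-iodo-5,9-dimethyl-5-[(trimethylsilyl)ethynyl]deca-2,8-dien-1-ol | OC/C(I)=C/C[C@@](C)(C#C[Si](C)(C)C)CCC=C(C)C | intermediate
9 | tert-butyldimethylsilyl ether of 8 | CC(C)(C)[Si](C)(C)OC/C(I)=C/C[C@@](C)(C#C[Si](C)(C)C)CCC=C(C)C | intermediate
10 | tert-butyl{[(2Z,5S)-5-ethynyl-2-iodo-5,9-dimethyldeca-2,8-dien-1-yl]oxy}dimethylsilane | CC(C)(C)[Si](C)(C)OC/C(I)=C/C[C@@](C)(C#C)CCC=C(C)C | intermediate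
11 | (2S)-but-3-ene-1,2-diol | C=C[C@H](O)CO | starting material
12 | (2S)-1,2-bis(triethylsilyloxy)but-3-ene | C=C[C@H](O[Si](CC)(CC)CC)CO[Si](CC)(CC)CC | intermediate
13 | (2E,4S)-2-methyl-4,5-bis(triethylsilyloxy)pent-2-enal | O=C/C(C)=C/[C@H](O[Si](CC)(CC)CC)CO[Si](CC)(CC)CC | intermediate
14 | propargylic alcohol: C1≡C2, C3–OH (3S by CIP here), 4E, C6–OTES (S), C7–OTES, (8Z)-C8–I, C12–OTBS, 11S | CC(C)=CCC[C@](C)(C#C[C@@H](O)/C(C)=C/[C@H](O[Si](CC)(CC)CC)CO[Si](CC)(CC)CC)C/C=C(I)/CO[Si](C)(C)C(C)(C)C | intermediate
15 | (1Z)-bis-allylic alcohol, 3R,6S,11S, otherwise as 14 | CC(C)=CCC[C@](C)(/C=C\[C@@H](O)/C(C)=C/[C@H](O[Si](CC)(CC)CC)CO[Si](CC)(CC)CC)C/C=C(I)/CO[Si](C)(C)C(C)(C)C | intermediate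
16 | senecioic acid (3-methylbut-2-enoic acid) | CC(C)=CC(=O)O | starting material
17 | C3 senecioate of 15 | CC(C)=CCC[C@](C)(/C=C\[C@@H](OC(=O)C=C(C)C)/C(C)=C/[C@H](O[Si](CC)(CC)CC)CO[Si](CC)(CC)CC)C/C=C(I)/CO[Si](C)(C)C(C)(C)C | intermediate
18 | C7 primary alcohol (C6–OTES, C12–OTBS) | CC(C)=CCC[C@](C)(/C=C\[C@@H](OC(=O)C=C(C)C)/C(C)=C/[C@H](O[Si](CC)(CC)CC)CO)C/C=C(I)/CO[Si](C)(C)C(C)(C)C | intermediate
19 | C7 carboxylic acid (C6–OTES, C12–OTBS) | CC(C)=CCC[C@](C)(/C=C\[C@@H](OC(=O)C=C(C)C)/C(C)=C/[C@H](O[Si](CC)(CC)CC)C(=O)O)C/C=C(I)/CO[Si](C)(C)C(C)(C)C | intermediate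
20 | seco acid (C6–OH, C12–OH, C7 acid) | CC(C)=CCC[C@](C)(/C=C\[C@@H](OC(=O)C=C(C)C)/C(C)=C/[C@H](O)C(=O)O)C/C=C(I)/CO | intermediate
21 | 13-membered α-hydroxy macrolactone with (Z)-vinyl iodide at C8 | CC(C)=CCC[C@]1(C)/C=C\[C@@H](OC(=O)C=C(C)C)/C(C)=C/[C@H](O)C(=O)OC/C(I)=C/C1 | intermediate
22 | C6-O,C8-dilithio derivative of 21 (not isolated) | CC(C)=CCC[C@]1(C)/C=C\[C@@H](OC(=O)C=C(C)C)/C(C)=C/[C@H](O[Li])C(=O)OC/C([Li])=C/C1 | intermediate
23 | bicyclic 2-oxido-oxetane (C7–C8 bond made, C7–O–C12 still intact, not isolated) | CC(C)=CCC[C@]1(C)/C=C\[C@@H](OC(=O)C=C(C)C)/C(C)=C/[C@H](O[Li])C2(O[Li])OC/C2=C/C1 | intermediate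
24 | 4,5-deoxy precursor: 11-membered (1Z,4E,8Z)-trienone, C3 senecioate, C6–OH, C12–OH | CC(C)=CCC[C@]1(C)/C=C\[C@@H](OC(=O)C=C(C)C)/C(C)=C/[C@H](O)C(=O)/C(CO)=C\C1 | intermediate
25 | CNP0163063.1 (3R,4S,5S,6S,11S) | CC(C)=CCC[C@]1(C)/C=C\[C@@H](OC(=O)C=C(C)C)[C@]2(C)O[C@H]2[C@H](O)C(=O)/C(CO)=C\C1 | target

Total step count: 19. Longest linear sequence: 17 (steps 1–8, then 11–19).

Steps most likely to fail

1. Step 18 (proposed new method). The vinyllithium may lose lithium carboxylate by β-elimination, which opens the ring to an allene. It may instead be quenched by proton transfer, or t-BuLi may add to an ester before the exchange is complete. The fallback uses known chemistry, sets out from 18 and comes back at 24, and it closes the carbocycle directly.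
   - Dess–Martin oxidation of 18 gives the α-silyloxy aldehyde F1.
   - An intramolecular Nozaki–Hiyama–Kishi reaction (CrCl2, cat. NiCl2, DMSO–THF, high dilution) joins C8 to C7 with retention of the alkene geometry and gives the cycloundecatrienol F2. Both C7 epimers serve.
   - Dess–Martin oxidation gives the bis-silylated enone F3, and TBAF/AcOH frees 24.

2. Step 12. Hydrogenolysis of the vinyl C–I bond, or slow turnover at the alkyne flanked by the quaternary carbon followed by over-reduction, may erode the material. The fallback sets out from 14 and comes back at 17, and it uses no hydrogen and no palladium.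
   - Steglich esterification of 14 with 16 gives the propargylic senecioate F4.
   - syn-Hydroboration with dicyclohexylborane gives the alkenylborane F5.
   - Protonolysis with acetic acid, which goes with retention, gives 17.

3. Step 17. The secondary allylic C6 hydroxyl may also be activated, or oligomerisation may compete with ring closure. The fallback sets out from 20 and comes back at 21. A Shiina macrolactonisation (2-methyl-6-nitrobenzoic anhydride, DMAP, high dilution) activates the acid instead of the alcohol and makes no new compound.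

Further compounds
F1 | step 18 | α-silyloxy aldehyde (C7 aldehyde, C6–OTES, C12–OTBS) | CC(C)=CCC[C@](C)(/C=C\[C@@H](OC(=O)C=C(C)C)/C(C)=C/[C@H](O[Si](CC)(CC)CC)C=O)C/C=C(I)/CO[Si](C)(C)C(C)(C)C
F2 | step 18 | cycloundecatrienol (C7 carbinol, both epimers) | CC(C)=CCC[C@]1(C)/C=C\[C@@H](OC(=O)C=C(C)C)/C(C)=C/[C@H](O[Si](CC)(CC)CC)C(O)/C(CO[Si](C)(C)C(C)(C)C)=C\C1
F3 | step 18 | bis-silylated enone | CC(C)=CCC[C@]1(C)/C=C\[C@@H](OC(=O)C=C(C)C)/C(C)=C/[C@H](O[Si](CC)(CC)CC)C(=O)/C(CO[Si](C)(C)C(C)(C)C)=C\C1
F4 | step 12 | propargylic senecioate | CC(C)=CCC[C@](C)(C#C[C@@H](OC(=O)C=C(C)C)/C(C)=C/[C@H](O[Si](CC)(CC)CC)CO[Si](CC)(CC)CC)C/C=C(I)/CO[Si](C)(C)C(C)(C)C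
F5 | step 12 | alkenylborane (dicyclohexylboryl on C2, cis to the new C1–H) | CC(C)=CCC[C@](C)(/C=C(/B(C1CCCCC1)C1CCCCC1)[C@@H](OC(=O)C=C(C)C)/C(C)=C/[C@H](O[Si](CC)(CC)CC)CO[Si](CC)(CC)CC)C/C=C(I)/CO[Si](C)(C)C(C)(C)C
F0 | step 17 | none | none
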